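## Retrosynthetic overview

1. Target 8 ⇐ diene cis-diol 7: both allylic benzoates (C2–O and C5–O) are installed last, in one palladium-catalysed trans-1,4-dibenzoyloxylation (key C–O bonds).
2. 7 ⇐ epoxy enone 5 by Wharton transposition (ketone carbon becomes an alkene CH, the C6–O bond is kept).
3. 5 ⇐ achiral p-quinol 4 by a desymmetrising asymmetric epoxidation (C–O bonds; sets C1 and C6 absolutely).
4. 4 ⇐ 4-hydroxybenzyl benzoate 3 ⇐ 4-hydroxybenzyl alcohol 1 + benzoic acid 2 (oxidative dearomatisation; esterification).
5. Ring order: the six-membered carbocycle comes intact from the arene; the only ring formed is the oxirane of 5 (step 3), which is opened again in step 4.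

Numbering used in the text: C1 = quaternary carbinol carbon, C2 and C5 = benzoyloxy-bearing carbons, C6 = secondary carbinol carbon. The target is (1S,2R,5R,6S), with C1–OH, C6–OH and C2–OBz on one face and C5–OBz on the other.

Assumption: the quinidine-derived amine in step 3 is taken to give 5; if it gives the antipode, the quinine-derived pseudoenantiomer is used under the same conditions.

## Route

Step 1
Reactants: 1 4-hydroxybenzyl alcohol; 2 benzoic acid
Product: 3 4-hydroxybenzyl benzoate
Conditions: PPh3, DIAD, THF, 0 °C to rt
Reagents that add atoms: none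
Why: Mitsunobu esterification is chemoselective for the benzylic alcohol over the phenol, because only the alcohol is activated as its oxyphosphonium ion and the much more acidic benzoic acid supplies the nucleophile; no stereocentre is formed.

Step 2
Reactants: 3 4-hydroxybenzyl benzoate
Product: 4 (1-hydroxy-4-oxocyclohexa-2,5-dien-1-yl)methyl benzoate
Conditions: PhI(OAc)2 (1.2 equiv), MeCN/H2O 3:1, 0 °C
Reagents that add atoms: water, O
Why: Oxidative dearomatisation of a para-alkylphenol by trivalent iodine, with water trapping the para carbon, gives the achiral p-quinol, whose mirror plane makes the two enone halves enantiotopic.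

Step 3
Reactants: 4 (1-hydroxy-4-oxocyclohexa-2,5-dien-1-yl)methyl benzoate
Product: 5 [(1R,5S,6S)-5-hydroxy-2-oxo-7-oxabicyclo[4.1.0]hept-3-en-5-yl]methyl benzoate (oxirane cis to the tertiary OH)
Conditions: 9-amino(9-deoxy)epiquinidine (10 mol%), CF3CO2H (20 mol%), 50% aq. H2O2 (1.2 equiv), 1,4-dioxane, 30 °C, stopped at about 90% conversion
Reagents that add atoms: hydrogen peroxide, OO
Why: Proposed new method: a desymmetrising Weitz–Scheffer-type epoxidation under iminium catalysis, in which the cinchona primary amine condenses with the dienone carbonyl, H2O2 adds to one of the two enantiotopic β-carbons and the enamine closes the oxirane; the tertiary hydroxyl (smaller than CH2OBz and a hydrogen-bond donor to H2O2) fixes attack to its own face, so the face preference of the catalyst becomes the choice of one enantiotopic alkene and sets the quaternary carbon and both oxirane carbons together, while the minor enantiomer is the matched substrate for a second epoxidation to the meso bis-epoxide and is thereby removed; the closest known reactions are the cinchona-amine/H2O2 asymmetric epoxidation of simple cyclic enones and the hydroxyl-directed syn epoxidation of p-quinols with basic hydroperoxides.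

Step 4
Reactants: 5 [(1R,5S,6S)-5-hydroxy-2-oxo-7-oxabicyclo[4.1.0]hept-3-en-5-yl]methyl benzoate
Product: 7 [(1S,6S)-1,6-dihydroxycyclohexa-2,4-dien-1-yl]methyl benzoate, via epoxy hydrazone 6 (not isolated)
Conditions: N2H4·H2O (2 equiv), AcOH (0.2 equiv), MeOH, 0 °C to rt; crude 7 used at once
Reagents that add atoms: hydrazine, NN
Why: Wharton transposition: hydrazone formation, oxirane opening to the vinyl diazene and loss of N2 convert the epoxy ketone into the transposed allylic alcohol, so the C6–O bond (and with it the cis-1,6-diol) is never broken and the former enone alkene becomes part of the 2,4-diene.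

Step 5
Reactants: 7 [(1S,6S)-1,6-dihydroxycyclohexa-2,4-dien-1-yl]methyl benzoate; 2 benzoic acid (4 equiv used, 2 incorporated)
Product: 8 [(1S,2R,5R,6S)-2,5-bis(benzoyloxy)-1,6-dihydroxycyclohex-3-en-1-yl]methyl benzoate
Conditions: Pd(OAc)2 (5 mol%), p-benzoquinone (1.2 equiv, added over 4 h), PhCO2Li (2 equiv), acetone, 25 °C
Reagents that add atoms: none
Why: Proposed new method: a hydroxyl-directed, regio- and diastereoselective trans-1,4-dibenzoyloxylation of a free ipso/ortho diene cis-diol, in which divalent palladium, held on the diol face by the two hydroxyls, activates the diene, external benzoate attacks C5 (the terminus beside CH(OH), not the neopentyl terminus C2) on the face anti to palladium and anti to the C6 hydroxyl, and the resulting (π-allyl)palladium benzoate, in the absence of chloride, passes its bound benzoate to C2 on the palladium (diol) face while benzoquinone takes up the zerovalent palladium; this forms both allylic C–O bonds and sets C5 (R) and C2 (R) in one step; the closest known reaction is the Bäckvall palladium/benzoquinone 1,4-diacyloxylation of simple cyclohexa-1,3-dienes, which is trans-selective without chloride.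

## Compound list

1 | 4-hydroxybenzyl alcohol | OCc1ccc(O)cc1 | starting material
2 | benzoic acid | OC(=O)c1ccccc1 | starting material
3 | 4-hydroxybenzyl benzoate | O=C(OCc1ccc(O)cc1)c1ccccc1 | intermediate
4 | (1-hydroxy-4-oxocyclohexa-2,5-dien-1-yl)methyl benzoate (achiral p-quinol) | O=C(OCC1(O)C=CC(=O)C=C1)c1ccccc1 | intermediate
5 | [(1R,5S,6S)-5-hydroxy-2-oxo-7-oxabicyclo[4.1.0]hept-3-en-5-yl]methyl benzoate | O=C(OC[C@@]1(O)C=CC(=O)[C@@H]2O[C@H]12)c1ccccc1 | intermediate
6 | hydrazone of 5 at the ketone carbon, same configuration (not isolated) | O=C(OC[C@@]1(O)C=CC(=NN)[C@@H]2O[C@H]12)c1ccccc1 | intermediate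
7 | [(1S,6S)-1,6-dihydroxycyclohexa-2,4-dien-1-yl]methyl benzoate | O=C(OC[C@@]1(O)C=CC=C[C@@H]1O)c1ccccc1 | intermediate
8 | [(1S,2R,5R,6S)-2,5-bis(benzoyloxy)-1,6-dihydroxycyclohex-3-en-1-yl]methyl benzoate | O=C(OC[C@@]1(O)[C@H](OC(=O)c2ccccc2)C=C[C@@H](OC(=O)c2ccccc2)[C@@H]1O)c1ccccc1 | target

## Step count and risks

Total steps: 5. Longest linear sequence: 5 (from 1).

The three steps most likely to fail, in route order:

**Step 3 (proposed new step).** The risks are low enantioselectivity, leakage to the anti epoxide, and over-oxidation to the bis-epoxide. The fallback uses known chemistry and replaces asymmetric catalysis by substrate-directed epoxidation plus enzymatic resolution. It sets out from 4. tBuOOH/DBU (CH2Cl2, 0 °C) gives, by hydroxyl-directed Weitz–Scheffer epoxidation, the racemic cis-epoxy enone F1. The Wharton conditions of step 4 convert this, through the racemic epoxy hydrazone F2 (not isolated), into the racemic diene cis-diol F3. Lipase-catalysed acylation (immobilised Candida antarctica lipase B, vinyl acetate, MTBE, 30 °C) is expected from the Kazlauskas rule to esterify the (6R) alcohol, with the quaternary carbon as the large group. This gives the acetate of the (1R,6R) enantiomer F4 and leaves the (1S,6S) alcohol untouched; chromatography separates the two. The fallback comes back to the route at 7, at no more than 50% yield.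

**Step 4.** The risks are conjugate addition of hydrazine to the remaining enone, hydrazinolysis of the benzoate, and dimerisation or aromatisation of 7. The fallback is the radical alternative to the Wharton transposition and sets out from 5. Luche reduction (NaBH4, CeCl3·7H2O, MeOH, −78 °C) gives the epoxy allylic alcohol F5; either carbinol epimer serves. 1,1'-Thiocarbonyldiimidazole (DMAP, CH2Cl2) acylates only the secondary hydroxyl, giving the imidazolylthiocarbonate F6. Bu3SnH/AIBN (PhMe, 80 °C) then generates the carbon radical next to the oxirane, which opens to the alkoxy radical and is reduced (Barton–McCombie-type radical epoxide fragmentation). The fallback comes back to the route at 7.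

**Step 5 (proposed new step).** The risks are facial or regiochemical leakage, 1,2- instead of 1,4-addition at the hindered C2 terminus, oxidation of the allylic C6 carbinol, acid-promoted aromatisation, and Diels–Alder reaction of 7 with benzoquinone. The fallback uses known chemistry (singlet-oxygen route) and sets out from 7.
- 2,2-Dimethoxypropane/PPTS (acetone, rt) gives the acetonide F7.
- Photooxygenation (O2, tetraphenylporphyrin, visible light, CH2Cl2, −78 °C) adds singlet oxygen to the diene face anti to the dioxolane, giving the endoperoxide F8 with both new C–O bonds on the face of the C5 benzoate.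
- Et3N (CH2Cl2, 0 °C) effects a Kornblum–DeLaMare rearrangement by removing the C2–H, giving the hydroxy enone F9 (C2 ketone, C5 hydroxyl kept).
- Luche reduction (NaBH4, CeCl3·7H2O, MeOH, −78 °C), with hydride adding anti to the ring-fusion C1–O bond, gives the enediol F10 with C2–OH cis to the C1 oxygen.
- BzCl/pyridine/DMAP gives the dibenzoate acetonide F11.
- Aqueous CF3CO2H (CH2Cl2, 0 °C) removes the acetonide.

The fallback comes back to the route at 8.

## Further compounds

F1 | step 3 | racemic cis-epoxy enone (5 and its enantiomer, 1:1) | O=C(OC[C@@]1(O)C=CC(=O)[C@@H]2O[C@H]12)c1ccccc1.O=C(OC[C@]1(O)C=CC(=O)[C@H]2O[C@@H]12)c1ccccc1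
F2 | step 3 | racemic epoxy hydrazone (6 and its enantiomer, 1:1; not isolated) | O=C(OC[C@@]1(O)C=CC(=NN)[C@@H]2O[C@H]12)c1ccccc1.O=C(OC[C@]1(O)C=CC(=NN)[C@H]2O[C@@H]12)c1ccccc1
F3 | step 3 | racemic diene cis-diol (7 and its enantiomer, 1:1) | O=C(OC[C@@]1(O)C=CC=C[C@@H]1O)c1ccccc1.O=C(OC[C@]1(O)C=CC=C[C@H]1O)c1ccccc1
F4 | step 3 | [(1R,6R)-6-acetoxy-1-hydroxycyclohexa-2,4-dien-1-yl]methyl benzoate (acetate of the enantiomer of 7) | O=C(OC[C@]1(O)C=CC=C[C@H]1OC(C)=O)c1ccccc1
F5 | step 4 | epoxy allylic alcohol from 1,2-reduction of 5 (carbinol epimers) | O=C(OC[C@@]1(O)C=CC(O)[C@@H]2O[C@H]12)c1ccccc1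
F6 | step 4 | O-(imidazol-1-ylcarbonothioyl) derivative of F5 at the secondary carbinol | O=C(OC[C@@]1(O)C=CC(OC(=S)n3ccnc3)[C@@H]2O[C@H]12)c1ccccc1
F7 | step 5 | acetonide of 7 (cis-fused 2,2-dimethyl-1,3-dioxolane on the C1/C6 oxygens) | O=C(OC[C@]12OC(C)(C)O[C@H]1C=CC=C2)c1ccccc1
F8 | step 5 | endoperoxide of F7 (C2,C5-epidioxy, anti to the dioxolane) | O=C(OC[C@]12OC(C)(C)O[C@H]1[C@@H]3OO[C@H]2C=C3)c1ccccc1
F9 | step 5 | hydroxy enone (C2 ketone, C3=C4, C5–OH, acetonide) | O=C(OC[C@]12OC(C)(C)O[C@H]1[C@H](O)C=CC2=O)c1ccccc1
F10 | step 5 | enediol (C2–OH cis to the C1 oxygen, C5–OH trans to the C6 oxygen, acetonide) | O=C(OC[C@]12OC(C)(C)O[C@H]1[C@H](O)C=C[C@H]2O)c1ccccc1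
F11 | step 5 | 2,5-dibenzoate acetonide (acetonide of 8) | O=C(OC[C@]12OC(C)(C)O[C@H]1[C@H](OC(=O)c3ccccc3)C=C[C@H]2OC(=O)c3ccccc3)c1ccccc1
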